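## Retrosynthetic overview

1. Target 31 ⇐ O‑acetylation and hydroxyl‑directed Sharpless epoxidation (C10=C11) of macrocyclic diol 29.
2. 29 ⇐ the 14‑membered ring is closed last, at C4–C5, by intramolecular π‑allyl/vinylstannane (Stille) coupling of seco‑chloride 28.
3. 28 ⇐ Wittig homologation at C2 and asymmetric alkenylzinc union (C11–C12) of alkyne–stannane 19 with lactone aldehyde 11.
4. 11 ⇐ ozonolytic opening of the cyclopentene‑fused α‑methylene lactone 8. Its cis‑fused γ‑lactone (C1, C14) comes from the key step, an oxidative radical [3+2] annulation of cyclopentadiene with malonic acid (C14–C15 and C1–O bonds).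
5. Ring order: γ‑lactone (on a sacrificial cyclopentene) → cyclopentene cleaved → macrocycle → epoxide.

Labels (local, not IUPAC locants): C1–C14 are the macrocycle carbons in the order of the target SMILES. C1 = lactone O–CH, C3/C7/C11 carry the methyls, C12 = OAc carbon, C14 = ring‑fusion CH; C15 = lactone α‑carbon, C16 = lactone C=O, C17 = exocyclic CH2.

Assumption: sodium cyclopentadienide (THF solution) is taken as the purchasable source of cyclopentadiene; 2‑(triphenylphosphoranylidene)propanal and (dibromomethyl)tributylstannane are used as reagents.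

## Route

Step 1
Reactants: 1 sodium cyclopentadienide; 2 malonic acid
Product: 4 rac-(3aS,6aS)-2-oxo-3,3a,4,6a-tetrahydro-2H-cyclopenta[b]furan-3-carboxylic acid, via cyclopenta-1,3-diene 3 (not isolated)
Conditions: 2 (4 equiv), AcOH, 15 °C, add 1 (2 M in THF); then Mn(OAc)3·2H2O (2.2 equiv), Cu(OAc)2·H2O (0.1 equiv), 25 °C
Reagents that add atoms: none
Why: Oxidative free‑radical carbolactonisation of a conjugated diene (Mn(OAc)3 γ‑lactone annulation): the malonyl radical made by trivalent manganese adds to a diene terminus (C14–C15 bond), the allyl radical is oxidised to the allyl cation by trivalent manganese or divalent copper, and the carboxyl group closes on the neighbouring carbon from the same face, so C1 and C14 are necessarily cis (5,5‑fusion; racemic, C3 not controlled).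

Step 2
Reactants: 4 rac-(3aS,6aS)-2-oxo-3,3a,4,6a-tetrahydro-2H-cyclopenta[b]furan-3-carboxylic acid
Product: 6 (3aS,6aS)-2-oxo-3,3a,4,6a-tetrahydro-2H-cyclopenta[b]furan-3-carboxylic acid, via 1-phenylethylammonium salt 5 (not isolated)
Conditions: 1-phenylethylamine (0.55 equiv, whichever enantiomer gives the less soluble salt with the 3aS,6aS acid), EtOAc/EtOH, crystallise twice, filter; 1 M HCl, EtOAc
Reagents that add atoms: none
Why: Classical resolution by diastereomeric salt crystallisation; no stereocentre is created, the (3aS,6aS) antipode (C1 and C14 of the target) is selected, and the labile C3 centre is irrelevant because it is destroyed in step 3.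

Step 3
Reactants: 6 (3aS,6aS)-2-oxo-3,3a,4,6a-tetrahydro-2H-cyclopenta[b]furan-3-carboxylic acid
Product: 8 (3aS,6aS)-3-methylidene-3,3a,4,6a-tetrahydro-2H-cyclopenta[b]furan-2-one, via Mannich base 7 (not isolated)
Conditions: Et2NH, 37% aq. CH2O, 25 °C; then NaOAc, AcOH, 70 °C
Reagents that add atoms: formaldehyde (C=O)
Why: Decarboxylative Mannich methylenation: the Mannich base of the malonic half‑acid loses CO2 and diethylamine to give the exocyclic alkene, C1 and C14 are untouched and the C3 centre disappears.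

Step 4
Reactants: 8 (3aS,6aS)-3-methylidene-3,3a,4,6a-tetrahydro-2H-cyclopenta[b]furan-2-one
Product: 11 2-[(2R,3S)-2-(dimethoxymethyl)-4-methylidene-5-oxooxolan-3-yl]acetaldehyde, via methoxy hydroperoxide aldehyde 9 (not isolated), via methoxy hydroperoxide acetal 10 (not isolated)
Conditions: O3 (1.0 equiv, Sudan red end point), NaHCO3, CH2Cl2/MeOH, −78 °C; TsOH·H2O, 23 °C; NaHCO3, Me2S
Reagents that add atoms: ozone ([O-][O+]=O); methanol (CO)
Why: Ozonolysis with Schreiber terminal differentiation: ozone attacks the strained electron‑rich cyclopentene much faster than the acrylate‑type exocyclic alkene, the carbonyl oxide forms at the carbon remote from the electron‑withdrawing allylic lactone oxygen (C12) and is trapped by methanol, and the free C2 aldehyde is acetalised before the hydroperoxide is reduced, with no stereocentre affected.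

Step 5
Reactants: 12 2-methylprop-2-en-1-ol; 13 1-bromobut-2-yne
Product: 15 2-methylidenehept-5-yn-1-ol, via dilithiated alcohol 14 (not isolated)
Conditions: n-BuLi (2.1 equiv), TMEDA, Et2O/hexane, 0 → 23 °C; 13, THF, −78 → 0 °C; H2O
Reagents that add atoms: none
Why: Alkoxide‑directed allylic lithiation to the dianion followed by SN2 C‑alkylation with the propargylic bromide (attack at the unsubstituted CH2, the methyl‑capped alkyne terminus disfavours SN2′).

Step 6
Reactants: 15 2-methylidenehept-5-yn-1-ol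
Product: 16 [(2R)-2-(pent-3-yn-1-yl)oxiran-2-yl]methanol
Conditions: Ti(OiPr)4 (10 mol %), D-(−)-diisopropyl tartrate (13 mol %), t-BuOOH, 4 Å MS, CH2Cl2, −25 °C
Reagents that add atoms: tert-butyl hydroperoxide (CC(C)(C)OO)
Why: Sharpless asymmetric epoxidation of a 2‑substituted allylic alcohol; the D‑(−)‑tartrate catalyst epoxidises the face that makes the quaternary carbon (future C7) R, the mirror image of the L‑(+)‑tartrate outcome known for 2‑methylglycidol.

Step 7
Reactants: 16 [(2R)-2-(pent-3-yn-1-yl)oxiran-2-yl]methanol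
Product: 17 (2R)-2-methylhept-5-yne-1,2-diol
Conditions: LiAlH4, THF, 0 °C; aq. NaOH work-up
Reagents that add atoms: none
Why: SN2 hydride opening of the 2,2‑disubstituted epoxide at its CH2 terminus creates the C7 methyl group; the tertiary C–O bond is not broken, so C7 keeps its configuration (R).

Step 8
Reactants: 17 (2R)-2-methylhept-5-yne-1,2-diol
Product: 18 (2R)-2-hydroxy-2-methylhept-5-ynal
Conditions: SO3·pyridine, DMSO, Et3N, CH2Cl2, 0 °C
Reagents that add atoms: none
Why: Parikh–Doering oxidation of the only oxidisable (primary) hydroxyl; the α‑carbon is quaternary and cannot epimerise.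

Step 9
Reactants: 18 (2R)-2-hydroxy-2-methylhept-5-ynal
Product: 19 (1E,3R)-3-methyl-1-(tributylstannyl)oct-1-en-6-yn-3-ol
Conditions: CrCl2 (8 equiv), Bu3SnCHBr2, LiI, THF/DMF, 23 °C
Reagents that add atoms: (dibromomethyl)tributylstannane (CCCC[Sn](CCCC)(CCCC)C(Br)Br)
Why: Hodgson stannyl variant of the Takai olefination: the geminal dichromium reagent formed from Bu3SnCHBr2 and divalent chromium adds to the aldehyde and eliminates to give the E‑vinylstannane (C5=C6), with C7 unaffected.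

Step 10
Reactants: 19 (1E,3R)-3-methyl-1-(tributylstannyl)oct-1-en-6-yn-3-ol; 11 2-[(2R,3S)-2-(dimethoxymethyl)-4-methylidene-5-oxooxolan-3-yl]acetaldehyde
Product: 23 (4S,5R)-5-(dimethoxymethyl)-4-[(2S,3E,7R,8E)-2,7-dihydroxy-3,7-dimethyl-9-(tributylstannyl)nona-3,8-dien-1-yl]-3-methylideneoxolan-2-one, via methylzinc alkoxide 20 (not isolated), via alkenylzirconocene chloride 21 (not isolated), via alkenylzinc 22 (not isolated)
Conditions: 19, Me2Zn (1.05 equiv), toluene, 0 °C; Cp2ZrHCl (1.3 equiv), CH2Cl2, 40 °C; Me2Zn, toluene, −65 °C; (+)-MIB (10 mol %); 11, −30 → 0 °C; aq. NH4Cl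
Reagents that add atoms: none
Why: Wipf‑type hydrozirconation–transmetalation–asymmetric alkenylation: syn‑hydrozirconation puts Zr on the methyl‑bearing alkyne carbon (fixing the E C10=C11 geometry), Zr‑to‑Zn exchange gives the alkenylzinc, and the amino alcohol ligand (+)-MIB directs its 1,2‑addition to the Re face of the aldehyde, setting C12 as S under catalyst control.

Step 11
Reactants: 23 (4S,5R)-5-(dimethoxymethyl)-4-[(2S,3E,7R,8E)-2,7-dihydroxy-3,7-dimethyl-9-(tributylstannyl)nona-3,8-dien-1-yl]-3-methylideneoxolan-2-one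
Product: 24 (3aS,5S,7aR)-7-hydroxy-5-[(2E,6R,7E)-6-hydroxy-6-methyl-8-(tributylstannyl)octa-2,7-dien-2-yl]-3-methylidenehexahydro-2H-furo[2,3-c]pyran-2-one
Conditions: PPTS (0.2 equiv), acetone/H2O (10:1), 45 °C
Reagents that add atoms: water (O)
Why: Acid‑catalysed acetal hydrolysis assisted by the C12 hydroxyl; the unmasked C2 aldehyde is held as the six‑membered lactol (anomeric centre uncontrolled and lost in step 12).

Step 12
Reactants: 24 (3aS,5S,7aR)-7-hydroxy-5-[(2E,6R,7E)-6-hydroxy-6-methyl-8-(tributylstannyl)octa-2,7-dien-2-yl]-3-methylidenehexahydro-2H-furo[2,3-c]pyran-2-one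
Product: 25 (4S,5S)-4-[(2S,3E,7R,8E)-2,7-dihydroxy-3,7-dimethyl-9-(tributylstannyl)nona-3,8-dien-1-yl]-3-methylidene-5-[(1E)-2-methyl-3-oxoprop-1-en-1-yl]oxolan-2-one
Conditions: Ph3P=C(CH3)CHO, toluene, 90 °C
Reagents that add atoms: 2-(triphenylphosphoranylidene)propanal (CC(C=O)=P(c1ccccc1)(c1ccccc1)c1ccccc1)
Why: Wittig olefination of the lactol through its open hydroxy‑aldehyde form; the formyl‑stabilised ylide gives the E‑trisubstituted C2=C3 enal under thermodynamic control, and C1 is not exposed to base.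

Step 13
Reactants: 25 (4S,5S)-4-[(2S,3E,7R,8E)-2,7-dihydroxy-3,7-dimethyl-9-(tributylstannyl)nona-3,8-dien-1-yl]-3-methylidene-5-[(1E)-2-methyl-3-oxoprop-1-en-1-yl]oxolan-2-one
Product: 26 (4S,5S)-4-[(2S,3E,7R,8E)-2,7-dihydroxy-3,7-dimethyl-9-(tributylstannyl)nona-3,8-dien-1-yl]-5-[(1E)-3-hydroxy-2-methylprop-1-en-1-yl]-3-methylideneoxolan-2-one
Conditions: NaBH4, CeCl3·7H2O, MeOH, −78 °C
Reagents that add atoms: none
Why: Luche 1,2‑reduction: cerium‑activated NaBH4 reduces the enal carbonyl only, leaving the α‑methylene lactone and the stannane intact.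

Step 14
Reactants: 26 (4S,5S)-4-[(2S,3E,7R,8E)-2,7-dihydroxy-3,7-dimethyl-9-(tributylstannyl)nona-3,8-dien-1-yl]-5-[(1E)-3-hydroxy-2-methylprop-1-en-1-yl]-3-methylideneoxolan-2-one
Product: 28 (4S,5S)-5-[(1E)-3-chloro-2-methylprop-1-en-1-yl]-4-[(2S,3E,7R,8E)-2,7-dihydroxy-3,7-dimethyl-9-(tributylstannyl)nona-3,8-dien-1-yl]-3-methylideneoxolan-2-one, via allylic mesylate 27 (not isolated)
Conditions: MsCl (1.1 equiv), 2,4,6-collidine, LiCl, DMF, 0 °C
Reagents that add atoms: lithium chloride ([Li+].[Cl-])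
Why: Collington–Meyers chlorination: only the unhindered primary allylic hydroxyl is mesylated and displaced by chloride (SN2, no allylic transposition), the secondary and tertiary hydroxyls stay free.

Step 15
Reactants: 28 (4S,5S)-5-[(1E)-3-chloro-2-methylprop-1-en-1-yl]-4-[(2S,3E,7R,8E)-2,7-dihydroxy-3,7-dimethyl-9-(tributylstannyl)nona-3,8-dien-1-yl]-3-methylideneoxolan-2-one
Product: 29 (3aS,5S,6E,10R,11E,14E,15aS)-5,10-dihydroxy-6,10,14-trimethyl-3-methylidene-3a,4,5,8,9,10,13,15a-octahydrocyclotetradeca[b]furan-2(3H)-one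
Conditions: Pd2(dba)3 (10 mol %), AsPh3 (40 mol %), NMP/THF, 50 °C, 1 mM, syringe-pump addition
Reagents that add atoms: none
Why: Intramolecular Stille coupling of an allylic chloride: zerovalent palladium ionises the C4 chloride to a π‑allyl complex, Sn‑to‑Pd transmetalation and reductive elimination form the C4–C5 bond at the unsubstituted allyl terminus with retention of both alkene geometries (neutral conditions, so no O‑allylation), high dilution favours the 14‑membered ring, and no stereocentre is created.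

Step 16
Reactants: 29 (3aS,5S,6E,10R,11E,14E,15aS)-5,10-dihydroxy-6,10,14-trimethyl-3-methylidene-3a,4,5,8,9,10,13,15a-octahydrocyclotetradeca[b]furan-2(3H)-one
Product: 30 des-acetyl target (C10–C11 epoxide; C12–OH free; local labels 1S,7R,10S,11S,12S,14S)
Conditions: Ti(OiPr)4 (1.2 equiv), L-(+)-diisopropyl tartrate (1.5 equiv), t-BuOOH (2 equiv), 4 Å MS, CH2Cl2, −20 °C
Reagents that add atoms: tert-butyl hydroperoxide (CC(C)(C)OO)
Why: Sharpless asymmetric epoxidation in its matched kinetic‑resolution mode: the titanium L‑(+)‑tartrate catalyst epoxidises the 12S secondary allylic alcohol rapidly on the face that gives the erythro epoxy alcohol (C10 and C11 set together, E geometry transferred), while the tertiary allylic alcohol, the other alkenes and any 12R epimer react far more slowly.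

Step 17
Reactants: 30 des-acetyl target
Product: 31 CNP0288879.3 (target; local labels 1S,7R,10S,11R,12S,14S)
Conditions: Ac2O, pyridine, DMAP (cat.), CH2Cl2, 0 °C
Reagents that add atoms: acetic anhydride (CC(=O)OC(C)=O)
Why: DMAP‑catalysed acetylation of the secondary alcohol with retention at C12; the hindered tertiary C7 hydroxyl is not acylated.

## Compound list

1 | sodium cyclopentadienide | [Na+].c1cc[cH-]c1 | starting material
2 | malonic acid | OC(=O)CC(=O)O | starting material
3 | cyclopenta-1,3-diene | C1C=CC=C1 | intermediate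
4 | rac-(3aS,6aS)-2-oxo-3,3a,4,6a-tetrahydro-2H-cyclopenta[b]furan-3-carboxylic acid (cis-fused racemate, C3 epimers; one enantiomer drawn) | OC(=O)C1C(=O)O[C@H]2C=CC[C@@H]12 | intermediate
5 | 1-phenylethylammonium (3aS,6aS)-2-oxo-3,3a,4,6a-tetrahydro-2H-cyclopenta[b]furan-3-carboxylate (one enantiomer of the amine, its stereocentre left unspecified in the SMILES) | [O-]C(=O)C1C(=O)O[C@H]2C=CC[C@@H]12.CC([NH3+])c1ccccc1 | intermediate
6 | (3aS,6aS)-2-oxo-3,3a,4,6a-tetrahydro-2H-cyclopenta[b]furan-3-carboxylic acid (single enantiomer) | OC(=O)C1C(=O)O[C@H]2C=CC[C@@H]12 | intermediate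
7 | (3aS,6aS)-3-[(diethylamino)methyl]-2-oxo-3,3a,4,6a-tetrahydro-2H-cyclopenta[b]furan-3-carboxylic acid | CCN(CC)CC1(C(=O)O)C(=O)O[C@H]2C=CC[C@@H]12 | intermediate
8 | (3aS,6aS)-3-methylidene-3,3a,4,6a-tetrahydro-2H-cyclopenta[b]furan-2-one | C=C1C(=O)O[C@H]2C=CC[C@@H]12 | intermediate
9 | (2R,3S)-3-(2-hydroperoxy-2-methoxyethyl)-4-methylidene-5-oxooxolane-2-carbaldehyde | C=C1C(=O)O[C@@H](C=O)[C@H]1CC(OC)OO | intermediate
10 | (4S,5R)-5-(dimethoxymethyl)-4-(2-hydroperoxy-2-methoxyethyl)-3-methylideneoxolan-2-one | C=C1C(=O)O[C@@H](C(OC)OC)[C@H]1CC(OC)OO | intermediate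
11 | 2-[(2R,3S)-2-(dimethoxymethyl)-4-methylidene-5-oxooxolan-3-yl]acetaldehyde | C=C1C(=O)O[C@@H](C(OC)OC)[C@H]1CC=O | intermediate
12 | 2-methylprop-2-en-1-ol | C=C(C)CO | starting material
13 | 1-bromobut-2-yne | CC#CCBr | starting material
14 | lithium 2-(lithiomethyl)prop-2-en-1-olate | [Li]CC(=C)CO[Li] | intermediate
15 | 2-methylidenehept-5-yn-1-ol | C=C(CO)CCC#CC | intermediate
16 | [(2R)-2-(pent-3-yn-1-yl)oxiran-2-yl]methanol | CC#CCC[C@@]1(CO)CO1 | intermediate
17 | (2R)-2-methylhept-5-yne-1,2-diol | CC#CCC[C@@](C)(O)CO | intermediate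
18 | (2R)-2-hydroxy-2-methylhept-5-ynal | CC#CCC[C@@](C)(O)C=O | intermediate
19 | (1E,3R)-3-methyl-1-(tributylstannyl)oct-1-en-6-yn-3-ol | CC#CCC[C@@](C)(O)/C=C/[Sn](CCCC)(CCCC)CCCC | intermediate
20 | methyl{[(1E,3R)-3-methyl-1-(tributylstannyl)oct-1-en-6-yn-3-yl]oxy}zinc | CC#CCC[C@@](C)(O[Zn]C)/C=C/[Sn](CCCC)(CCCC)CCCC | intermediate
21 | chlorobis(cyclopentadienyl)[(2E,6R,7E)-6-methyl-6-[(methylzincio)oxy]-8-(tributylstannyl)octa-2,7-dien-2-yl]zirconium | C/C(=C\CC[C@@](C)(O[Zn]C)/C=C/[Sn](CCCC)(CCCC)CCCC)[Zr](Cl)(C1C=CC=C1)C1C=CC=C1 | intermediate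
22 | methyl[(2E,6R,7E)-6-methyl-6-[(methylzincio)oxy]-8-(tributylstannyl)octa-2,7-dien-2-yl]zinc | C/C(=C\CC[C@@](C)(O[Zn]C)/C=C/[Sn](CCCC)(CCCC)CCCC)[Zn]C | intermediate
23 | (4S,5R)-5-(dimethoxymethyl)-4-[(2S,3E,7R,8E)-2,7-dihydroxy-3,7-dimethyl-9-(tributylstannyl)nona-3,8-dien-1-yl]-3-methylideneoxolan-2-one | C=C1C(=O)O[C@@H](C(OC)OC)[C@H]1C[C@H](O)/C(C)=C/CC[C@@](C)(O)/C=C/[Sn](CCCC)(CCCC)CCCC | intermediate
24 | (3aS,5S,7aR)-7-hydroxy-5-[(2E,6R,7E)-6-hydroxy-6-methyl-8-(tributylstannyl)octa-2,7-dien-2-yl]-3-methylidenehexahydro-2H-furo[2,3-c]pyran-2-one (lactol, anomer mixture) | C=C1C(=O)O[C@H]2C(O)O[C@@H](C[C@@H]12)/C(C)=C/CC[C@@](C)(O)/C=C/[Sn](CCCC)(CCCC)CCCC | intermediate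
25 | (4S,5S)-4-[(2S,3E,7R,8E)-2,7-dihydroxy-3,7-dimethyl-9-(tributylstannyl)nona-3,8-dien-1-yl]-3-methylidene-5-[(1E)-2-methyl-3-oxoprop-1-en-1-yl]oxolan-2-one | C=C1C(=O)O[C@@H](/C=C(\C)C=O)[C@H]1C[C@H](O)/C(C)=C/CC[C@@](C)(O)/C=C/[Sn](CCCC)(CCCC)CCCC | intermediate
26 | (4S,5S)-4-[(2S,3E,7R,8E)-2,7-dihydroxy-3,7-dimethyl-9-(tributylstannyl)nona-3,8-dien-1-yl]-5-[(1E)-3-hydroxy-2-methylprop-1-en-1-yl]-3-methylideneoxolan-2-one | C=C1C(=O)O[C@@H](/C=C(\C)CO)[C@H]1C[C@H](O)/C(C)=C/CC[C@@](C)(O)/C=C/[Sn](CCCC)(CCCC)CCCC | intermediate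
27 | primary allylic methanesulfonate of 26 | C=C1C(=O)O[C@@H](/C=C(\C)COS(C)(=O)=O)[C@H]1C[C@H](O)/C(C)=C/CC[C@@](C)(O)/C=C/[Sn](CCCC)(CCCC)CCCC | intermediate
28 | (4S,5S)-5-[(1E)-3-chloro-2-methylprop-1-en-1-yl]-4-[(2S,3E,7R,8E)-2,7-dihydroxy-3,7-dimethyl-9-(tributylstannyl)nona-3,8-dien-1-yl]-3-methylideneoxolan-2-one | C=C1C(=O)O[C@@H](/C=C(\C)CCl)[C@H]1C[C@H](O)/C(C)=C/CC[C@@](C)(O)/C=C/[Sn](CCCC)(CCCC)CCCC | intermediate
29 | (3aS,5S,6E,10R,11E,14E,15aS)-5,10-dihydroxy-6,10,14-trimethyl-3-methylidene-3a,4,5,8,9,10,13,15a-octahydrocyclotetradeca[b]furan-2(3H)-one (local labels 1S,7R,12S,14S; 2E,5E,10E) | C=C1C(=O)O[C@H]2/C=C(\C)C/C=C/[C@](C)(O)CC/C=C(\C)[C@@H](O)C[C@@H]12 | intermediate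
30 | des-acetyl target: C10–C11 epoxide, C12–OH (local labels 1S,7R,10S,11S,12S,14S; 2E,5E) | C=C1C(=O)O[C@H]2/C=C(\C)C/C=C/[C@](C)(O)CC[C@@H]3O[C@@]3(C)[C@@H](O)C[C@@H]12 | intermediate
31 | CNP0288879.3: C12 acetate of 30 (local labels 1S,7R,10S,11R,12S,14S; 2E,5E) | C=C1C(=O)O[C@H]2/C=C(\C)C/C=C/[C@](C)(O)CC[C@@H]3O[C@@]3(C)[C@@H](OC(C)=O)C[C@@H]12 | target

## Step count and risks

Total steps: 17. Longest linear sequence: 13 (steps 5–9, then 10–17).

Step 1 may fail through over‑oxidation of the α‑carboxy lactone, acetate capture of the allyl cation or diene dimerisation. The fallback sets out from 3 and returns at 4. Iodine‑atom‑transfer radical addition of iodoacetic acid to cyclopentadiene 3 (BEt3/air, benzene) gives rac-trans-2-(2-iodocyclopent-3-en-1-yl)acetic acid F1. NaHCO3 then closes it by intramolecular SN2 displacement with inversion at the iodide carbon to the cis‑fused lactone rac-(3aS,6aR)-3,3a,4,6a-tetrahydro-2H-cyclopenta[b]furan-2-one F2. α‑Carboxylation of F2 with methyl magnesium carbonate (MeOMgOCO2Me, DMF, then aqueous acid) gives racemic acid 4.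

Step 2 may fail because the desired salt may not crystallise cleanly (the amine enantiomer that gives 6 is chosen by trial). The fallback sets out from 4 and returns at 23, with no resolution. Racemic 4 is methylenated and ozonolysed exactly as in steps 3 and 4, giving racemic lactone F3 and racemic aldehyde F4. The (+)-MIB‑controlled addition of step 10 with enantiopure 19 then gives 23 together with its (C1S,C14R) diastereomer F5. Both are 12S,7R and differ in the relative configuration of C12 and C14, so they are separated by chromatography, and 23 continues at step 11.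

Step 15 may fail through oligomerisation, coupling at the substituted allyl terminus or E/Z scrambling of the π‑allyl. The fallback sets out from 28 and returns at 29. I2 (CH2Cl2, 0 °C) converts the vinylstannane of 28 with retention into the E‑vinyl iodide F6. A nickel‑catalysed reductive cross‑electrophile coupling (NiBr2·glyme, 4,4′-di-tert-butyl-2,2′-bipyridine, Zn dust, DMA, 1 mM) then joins the allyl chloride and vinyl iodide termini to give 29.

Further compounds
F1 | step 1 | rac-trans-2-(2-iodocyclopent-3-en-1-yl)acetic acid | OC(=O)C[C@@H]1CC=C[C@H]1I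
F2 | step 1 | rac-(3aS,6aR)-3,3a,4,6a-tetrahydro-2H-cyclopenta[b]furan-2-one (cis-fused) | C1C(=O)O[C@H]2C=CC[C@@H]12
F3 | step 2 | rac-(3aS,6aS)-3-methylidene-3,3a,4,6a-tetrahydro-2H-cyclopenta[b]furan-2-one (racemic 8) | C=C1C(=O)O[C@H]2C=CC[C@@H]12
F4 | step 2 | rac-2-[(2R,3S)-2-(dimethoxymethyl)-4-methylidene-5-oxooxolan-3-yl]acetaldehyde (racemic 11) | C=C1C(=O)O[C@@H](C(OC)OC)[C@H]1CC=O
F5 | step 2 | (4R,5S)-5-(dimethoxymethyl)-4-[(2S,3E,7R,8E)-2,7-dihydroxy-3,7-dimethyl-9-(tributylstannyl)nona-3,8-dien-1-yl]-3-methylideneoxolan-2-one | C=C1C(=O)O[C@H](C(OC)OC)[C@@H]1C[C@H](O)/C(C)=C/CC[C@@](C)(O)/C=C/[Sn](CCCC)(CCCC)CCCC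
F6 | step 15 | (4S,5S)-5-[(1E)-3-chloro-2-methylprop-1-en-1-yl]-4-[(2S,3E,7R,8E)-2,7-dihydroxy-9-iodo-3,7-dimethylnona-3,8-dien-1-yl]-3-methylideneoxolan-2-one | C=C1C(=O)O[C@@H](/C=C(\C)CCl)[C@H]1C[C@H](O)/C(C)=C/CC[C@@](C)(O)/C=C/I
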